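## Analysis of the target

Target 25 is a flavone: a 4H-chromen-4-one in which benzo ring A is fused to pyranone ring C, with aryl ring B on C2. It has no stereocentre, so the problem is entirely one of substitution pattern. Ring A is hexasubstituted with alternating free and methylated oxygens (5-OH, 6-OMe, 7-OH, 8-OMe), ring C carries a 3-methoxy group, and ring B is the symmetric 3',5'-dihydroxy-4'-methoxyphenyl group. The four phenols sit on electron-rich rings and are sensitive to air under base and to electrophiles, and the four methyl ethers cannot be distinguished by a late selective demethylation. Every oxygen therefore has to enter already differentiated, with the phenols masked as benzyl ethers until one final hydrogenolysis. The hard part is ring A: it has no C–H left and is unsymmetrical about the C4a–C8a bond (C5–OH against C8–OMe), so a classical phenol acylation would need a fully differentiated pentasubstituted phenol. The plan rests on C4a and C8a being neighbouring ring A carbons, one bonded to the acyl carbon C4 and the other to the ring oxygen O1. An acyl carbon and an oxygen on adjacent arene carbons are what the C(=O)–O unit of a carboxylic acid delivers across an aryne triple bond.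

## Retrosynthetic reasoning

**25 from 24.** The four O–benzyl bonds are cut last. All phenols then share one protecting group that leaves under neutral hydrogenolysis, which touches neither the methyl ethers nor the pyranone.

**24 from 23.** The C5–O bond is cut, leaving fluorine at C5 in 23. C5 is ortho to the C4 carbonyl, so the forward step is an addition–elimination at an activated aryl fluoride. The cut is made here because fluorine is needed earlier to steer the aryne, and putting the oxygen back as a benzyl ether adds no extra deprotection.

**23 from 21.** The O1–C2 bond of ring C is cut, giving the 2'-hydroxy-α-methoxychalcone 21. The forward step must add the phenol oxygen to the β-carbon and remove two hydrogens. The α-methoxy group of 21 becomes the 3-methoxy group, so no oxygenation of ring C is needed afterwards.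

**21 from 12 and 19 through 20.** The C4–C4a and O1–C8a bonds are cut together. This is the central disconnection: ring A becomes aryne 20 with its triple bond between C4a and C8a, released from silyl triflate 12, and everything else is the cinnamic acid 19. Cutting here joins two fragments of similar size in one step and avoids any electrophilic acylation of a crowded phenol. The forward reaction must place oxygen on C8a and the acyl carbon on C4a, which is why 12 carries fluorine next to C4a.

**19 from 16 and 17.** The Cα=Cβ double bond (C3=C2 of the flavone) is cut by an aldol-type condensation between aldehyde 16 and methyl methoxyacetate 17. Aldehyde 16 comes from ester 13 through 14 and 15 by benzylation and adjustment of the oxidation level.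

**12 from 1.** The C–Si and O–Tf bonds of 12 go back to bromophenol 8 (silyl shift from oxygen to carbon, then sulfonylation). The C–Br bond of 8 goes back to phenol 7, whose only free position is the right one. The C–O bond of 7 goes back to bromide 4, the C–Br bond of 4 to fluoroarene 3, the C–F bond of 3 to benzyl ether 2, and 2 to 2,6-dimethoxyphenol 1. Each substituent is placed by the directing effects of the two methoxy groups, so no isomer separation should be needed before the key step.

## Alternatives that were turned down

**Alternative 1: anodic closure of O1–C8a.** The O1–C8a bond would be made last, from the open-chain 2-methoxy-1,3-diketone A2, whose ring A still has hydrogen at C8a. Constant-current oxidation at a graphite anode would turn ring A into its radical cation, the enol oxygen would add at C8a, and loss of a second electron and two protons would give flavone A1.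
- For it: no fluorine placeholder and no later substitution are needed, the 5-oxygen is present from the start, and ring A has only one C–H. On the position of the new bond it is at least as strong as the aryne route, provided the reaction takes the C–H pathway.
- Against it: closing a pyranone by coupling an enol oxygen to an arene C–H of an acyl-deactivated tetraalkoxybenzene is not an established reaction type. The radical cation has alkoxy groups para to each other at C5 and C8, the arrangement that usually ends in oxidative dealkylation to a quinone. Ipso attack at C5 with loss of benzyl would give an isomeric chromone. The benzyl ethers and the doubly activated C3–H are further oxidisable sites.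
- Comparison: ring B has to be acetylated to keep it from being oxidised, which adds a second deprotection mode. The chosen route has a regiochemical question of its own but rests on a known reaction type and ends with one hydrogenolysis.

**Alternative 2: ring A folded from a pyranone-masked polyketide.** The C4a–C8a bond would be formed inside ring A. A magnesium alkoxide in the parent alcohol would open the 2-pyranone of A4, and the enolate at the side-chain methylene (C4a) would attack the released ester carbon (C8a) to give the 2,6-dihydroxyaryl diketone A3.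
- For it: ring A of A3 is symmetric, with hydroxyls on both C5 and C8a, so cyclodehydration to the flavone cannot go the wrong way and the 5-hydroxyl appears without a placeholder. On regiochemistry this is stronger than the aryne insertion.
- Against it: A4 is a trioxygenated pyranone with a dioxobutyl chain and would take a long linear synthesis. The chain has three carbonyl groups and two acidic sites, so retro-Claisen cleavage of the 1,3-diketone by alkoxide and aldol closure onto a ketone compete with the intended Claisen closure. The stereocentre of A3 is labile but irrelevant.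
- Comparison: the chosen route offers in its place a ring A built from cheap 2,6-dimethoxyphenol by aromatic substitution, and a convergent union of two benzenoid fragments.

**Alternative 3: ring A from a squarate by thermal ring expansion.** The C8–C8a bond would be formed by heating the 4-hydroxycyclobutenone A6. Its four-membered ring opens to a dienylketene, which closes by a 6π process onto the pyranone carbon C8a and tautomerises to the 5,8-hydroquinone A5.
- For it: every ring A carbon arrives with its oxygen, the key step is neutral and thermal, and the ring closure can only occur at C8a. On the regiochemistry of the ring-forming event it is stronger than the aryne insertion.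
- Against it: A6 has to be made by adding a metalated ring C nucleophile to one of two nearly equivalent carbonyl groups of a four-membered diketone, so the regiochemical problem is moved, not removed. Pyran-4-ones are easily attacked by organometallic reagents. A5 is an air-sensitive hydroquinone that needs selective 8-O-methylation, then acid to remove the tert-butyl group and hydrogenolysis for the benzyl groups.
- Comparison: the chosen route is shorter after the key step (three steps, one deprotection mode) and its intermediates are ordinary stable aryl ethers.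

Key step: step 11

## Route

Remark: reagents that only deliver a protecting group, a halogen or a heteroatom are not numbered; they are given with SMILES under each step.

Remark: (Z) for 18, 19 and 21 means that the methoxy group and the ring B aryl group are on the same side of the double bond; this geometry is lost in step 12 and has no bearing on the target.

**Step 1**
Reactants: 1 2,6-dimethoxyphenol
Product: 2 2-(benzyloxy)-1,3-dimethoxybenzene
Conditions: BnBr, K2CO3, DMF, 60 °C
Reagents that add atoms: benzyl bromide, BrCc1ccccc1
Why: Williamson ether synthesis; the phenoxide of 1 is alkylated by the primary benzylic bromide in an SN2 reaction.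

**Step 2**
Reactants: 2 2-(benzyloxy)-1,3-dimethoxybenzene
Product: 3 2-(benzyloxy)-4-fluoro-1,3-dimethoxybenzene
Conditions: Selectfluor (1.05 equiv), MeCN, 0 °C → rt
Reagents that add atoms: Selectfluor, F[N+]12CC[N+](CCl)(CC1)CC2.F[B-](F)(F)F.F[B-](F)(F)F
Why: Electrophilic aromatic fluorination with an N–F reagent; 2 is symmetric, and its two equivalent positions ortho to one methoxy and para to the other are the most activated, whereas C5 is para only to the twisted central benzyloxy group; one equivalent of reagent limits a second fluorination.

**Step 3**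
Reactants: 3 2-(benzyloxy)-4-fluoro-1,3-dimethoxybenzene
Product: 4 3-(benzyloxy)-1-bromo-5-fluoro-2,4-dimethoxybenzene
Conditions: NBS, MeCN, 0 °C → rt
Reagents that add atoms: N-bromosuccinimide, O=C1CCC(=O)N1Br
Why: Electrophilic aromatic bromination; the remaining position ortho to one methoxy and para to the other is far more nucleophilic than the position ortho to fluorine, which is para only to the twisted benzyloxy group.

**Step 4**
Reactants: 4 3-(benzyloxy)-1-bromo-5-fluoro-2,4-dimethoxybenzene
Product: 7 3-(benzyloxy)-5-fluoro-2,4-dimethoxyphenol, via aryllithium 5 (not isolated), via lithium aryl(triisopropoxy)borate 6 (not isolated)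
Conditions: B(OiPr)3, n-BuLi, THF/toluene, −78 °C (in situ quench); then H2O2, aq. NaOH, 0 °C → rt
Reagents that add atoms: hydrogen peroxide, OO
Why: Bromine–lithium exchange with the borate already present, then oxidation of the arylboron species by 1,2-migration of the aryl group from boron to oxygen; trapping 5 as it forms keeps it from exchanging a proton with the acidic C–H between bromine and fluorine of unreacted 4.

**Step 5**
Reactants: 7 3-(benzyloxy)-5-fluoro-2,4-dimethoxyphenol
Product: 8 3-(benzyloxy)-6-bromo-5-fluoro-2,4-dimethoxyphenol
Conditions: NBS (1.0 equiv), CH2Cl2, −20 → 0 °C, dark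
Reagents that add atoms: N-bromosuccinimide, O=C1CCC(=O)N1Br
Why: Electrophilic bromination of a phenol at its only free ring position, ortho to the hydroxyl; low temperature and dry solvent should suppress oxidation of the para-alkoxyphenol to a quinone.

**Step 6**
Reactants: 8 3-(benzyloxy)-6-bromo-5-fluoro-2,4-dimethoxyphenol
Product: 12 5-(benzyloxy)-3-fluoro-4,6-dimethoxy-2-(trimethylsilyl)phenyl trifluoromethanesulfonate, via aryl trimethylsilyl ether 9 (not isolated), via ortho-lithiated silyl ether 10 (not isolated), via lithium 2-silylphenoxide 11 (not isolated)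
Conditions: HMDS, THF, 65 °C, then evaporation; n-BuLi, THF, −100 °C; Tf2O, −100 °C → rt
Reagents that add atoms: hexamethyldisilazane, C[Si](C)(C)N[Si](C)(C)C; trifluoromethanesulfonic anhydride, O=S(=O)(OS(=O)(=O)C(F)(F)F)C(F)(F)F
Why: Standard entry to 2-(trimethylsilyl)aryl triflates: O-silylation, bromine–lithium exchange, retro-Brook 1,3-shift of silicon from oxygen to carbon, and O-triflation of the resulting phenoxide; at −100 °C the silyl shift should be faster than loss of LiF from the ortho-fluoroaryllithium 10.

**Step 7**
Reactants: 13 methyl 3,5-dihydroxy-4-methoxybenzoate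
Product: 14 methyl 3,5-bis(benzyloxy)-4-methoxybenzoate
Conditions: BnBr (2.4 equiv), K2CO3, DMF, 60 °C
Reagents that add atoms: benzyl bromide, BrCc1ccccc1
Why: Double Williamson etherification of the two equivalent phenols; the methyl ester is untouched by carbonate.

**Step 8**
Reactants: 14 methyl 3,5-bis(benzyloxy)-4-methoxybenzoate
Product: 15 [3,5-bis(benzyloxy)-4-methoxyphenyl]methanol
Conditions: LiAlH4, THF, 0 °C → rt
Reagents that add atoms: none
Why: Hydride reduction of the aryl ester to the benzylic alcohol; aryl ethers are inert.

**Step 9**
Reactants: 15 [3,5-bis(benzyloxy)-4-methoxyphenyl]methanol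
Product: 16 3,5-bis(benzyloxy)-4-methoxybenzaldehyde
Conditions: activated MnO2, CH2Cl2, rt
Reagents that add atoms: none
Why: Selective oxidation of a benzylic alcohol that stops at the aldehyde; the benzyl ethers are not attacked.

**Step 10**
Reactants: 16 3,5-bis(benzyloxy)-4-methoxybenzaldehyde; 17 methyl methoxyacetate
Product: 19 (Z)-3-[3,5-bis(benzyloxy)-4-methoxyphenyl]-2-methoxyprop-2-enoic acid, via methyl ester 18 (not isolated)
Conditions: 17 (3 equiv), NaOMe, MeOH/THF, 0 → 65 °C; then aq. NaOH, 65 °C; HCl to pH 2
Reagents that add atoms: sodium hydroxide, [Na+].[OH-]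
Why: Aldol-type condensation of the ester enolate with a non-enolisable aldehyde and E1cB dehydration, then saponification; the reversible elimination should favour the (Z) isomer, in which the aryl group is trans to the carbonyl, and crystallisation of the acid removes any minor isomer.

**Step 11**
Reactants: 12 5-(benzyloxy)-3-fluoro-4,6-dimethoxy-2-(trimethylsilyl)phenyl trifluoromethanesulfonate; 19 (Z)-3-[3,5-bis(benzyloxy)-4-methoxyphenyl]-2-methoxyprop-2-enoic acid
Product: 21 (Z)-1-[4-(benzyloxy)-6-fluoro-2-hydroxy-3,5-dimethoxyphenyl]-3-[3,5-bis(benzyloxy)-4-methoxyphenyl]-2-methoxyprop-2-en-1-one, via aryne 20 (not isolated)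
Conditions: 12 (1.5 equiv), CsF (4 equiv), THF, 125 °C, sealed tube
Reagents that add atoms: none
Why: Fluoride attacks silicon of 12 and triflate leaves, giving aryne 20 with its triple bond between C4a and C8a; the caesium carboxylate of 19 adds through oxygen to C8a, the aryl anion at C4a attacks the carbonyl of the aryl ester just formed through a four-membered alkoxide, and opening of that ring on the C–O side gives the phenoxide of 21, so O1–C8a and C4–C4a are made in one operation. The closest known reaction type is the fluoride-induced insertion of arynes into the C–O bond of carboxylic acids, α,β-unsaturated acids included, run at about 125 °C so that the acyl shift outruns protonation of the aryl anion to a simple aryl ester. No ring is closed and no stereocentre is created, and the (Z) double bond of 19 is not touched. The selectivity needed is between the two aryne carbons: fluorine on C5 is a stronger σ-acceptor than methoxy on C8, so it stabilises the in-plane charge developing at C4a better and leaves C8a as the more electrophilic terminus, while the 6-methoxy and 7-benzyloxy groups, each meta to one terminus, cancel. Because the 8-methoxy group pulls the other way and is the bulkier neighbour, only a moderate preference should be counted on, and the regioisomer with oxygen on C4a has to be separated here. Fluorine is the placeholder for the 5-oxygen because it is small, survives fluoride at this temperature and can later be displaced ortho to the carbonyl. Any 21 that closes to flavanone 22 by oxa-Michael addition under these basic conditions is not lost, since step 12 passes through 22.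

**Step 12**
Reactants: 21 (Z)-1-[4-(benzyloxy)-6-fluoro-2-hydroxy-3,5-dimethoxyphenyl]-3-[3,5-bis(benzyloxy)-4-methoxyphenyl]-2-methoxyprop-2-en-1-one
Product: 23 7-(benzyloxy)-2-[3,5-bis(benzyloxy)-4-methoxyphenyl]-5-fluoro-3,6,8-trimethoxy-4H-chromen-4-one, via 3-methoxyflavanone 22 (not isolated)
Conditions: I2 (10 mol %), DMSO, 120 °C
Reagents that add atoms: none
Why: Iodine-catalysed oxidative cyclisation of a 2'-hydroxychalcone; the phenol adds to the β-carbon (6-endo-trig oxa-Michael) to give 22, iodination at C3 and loss of HI give the C2=C3 bond, and DMSO reoxidises HI; both stereocentres of 22 are destroyed, and the α-methoxy group blocks closure to an aurone.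

**Step 13**
Reactants: 23 7-(benzyloxy)-2-[3,5-bis(benzyloxy)-4-methoxyphenyl]-5-fluoro-3,6,8-trimethoxy-4H-chromen-4-one
Product: 24 5,7-bis(benzyloxy)-2-[3,5-bis(benzyloxy)-4-methoxyphenyl]-3,6,8-trimethoxy-4H-chromen-4-one
Conditions: BnOH, NaH, DMF, 0 → 60 °C
Reagents that add atoms: benzyl alcohol, OCc1ccccc1
Why: Nucleophilic aromatic substitution by addition–elimination; the C4 carbonyl ortho to C5 stabilises the Meisenheimer adduct as an extended enolate, sodium bridging the carbonyl and the incoming alkoxide guides attack to the peri position, and fluoride is the best leaving group for this mechanism.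

**Step 14**
Reactants: 24 5,7-bis(benzyloxy)-2-[3,5-bis(benzyloxy)-4-methoxyphenyl]-3,6,8-trimethoxy-4H-chromen-4-one
Product: 25 5,7,3',5'-tetrahydroxy-3,6,8,4'-tetramethoxyflavone
Conditions: H2 (1 atm), 10% Pd/C, EtOAc/MeOH, rt
Reagents that add atoms: none
Why: Hydrogenolysis of four benzyl aryl ethers over palladium on carbon; the methyl ethers and the tetrasubstituted, vinylogous-ester C2=C3 bond of the flavone should be untouched under these conditions.

## Compound list

1 | 2,6-dimethoxyphenol | COc1cccc(OC)c1O | starting material
2 | 2-(benzyloxy)-1,3-dimethoxybenzene | COc1cccc(OC)c1OCc1ccccc1 | intermediate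
3 | 2-(benzyloxy)-4-fluoro-1,3-dimethoxybenzene | COc1ccc(F)c(OC)c1OCc1ccccc1 | intermediate
4 | 3-(benzyloxy)-1-bromo-5-fluoro-2,4-dimethoxybenzene | COc1c(Br)cc(F)c(OC)c1OCc1ccccc1 | intermediate
5 | [3-(benzyloxy)-5-fluoro-2,4-dimethoxyphenyl]lithium | [Li]c1cc(F)c(OC)c(OCc2ccccc2)c1OC | intermediate (not isolated)
6 | lithium [3-(benzyloxy)-5-fluoro-2,4-dimethoxyphenyl]tri(propan-2-yloxy)borate | [Li+].CC(C)O[B-](OC(C)C)(OC(C)C)c1cc(F)c(OC)c(OCc2ccccc2)c1OC | intermediate (not isolated)
7 | 3-(benzyloxy)-5-fluoro-2,4-dimethoxyphenol | COc1c(O)cc(F)c(OC)c1OCc1ccccc1 | intermediate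
8 | 3-(benzyloxy)-6-bromo-5-fluoro-2,4-dimethoxyphenol | COc1c(O)c(Br)c(F)c(OC)c1OCc1ccccc1 | intermediate
9 | [3-(benzyloxy)-6-bromo-5-fluoro-2,4-dimethoxyphenoxy]trimethylsilane | COc1c(O[Si](C)(C)C)c(Br)c(F)c(OC)c1OCc1ccccc1 | intermediate (not isolated)
10 | {4-(benzyloxy)-2-fluoro-3,5-dimethoxy-6-[(trimethylsilyl)oxy]phenyl}lithium | [Li]c1c(F)c(OC)c(OCc2ccccc2)c(OC)c1O[Si](C)(C)C | intermediate (not isolated)
11 | lithium 3-(benzyloxy)-5-fluoro-2,4-dimethoxy-6-(trimethylsilyl)phenolate | [Li+].[O-]c1c(OC)c(OCc2ccccc2)c(OC)c(F)c1[Si](C)(C)C | intermediate (not isolated)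
12 | 5-(benzyloxy)-3-fluoro-4,6-dimethoxy-2-(trimethylsilyl)phenyl trifluoromethanesulfonate | COc1c(OCc2ccccc2)c(OC)c(OS(=O)(=O)C(F)(F)F)c([Si](C)(C)C)c1F | intermediate
13 | methyl 3,5-dihydroxy-4-methoxybenzoate | COC(=O)c1cc(O)c(OC)c(O)c1 | starting material
14 | methyl 3,5-bis(benzyloxy)-4-methoxybenzoate | COC(=O)c1cc(OCc2ccccc2)c(OC)c(OCc2ccccc2)c1 | intermediate
15 | [3,5-bis(benzyloxy)-4-methoxyphenyl]methanol | COc1c(OCc2ccccc2)cc(CO)cc1OCc1ccccc1 | intermediate
16 | 3,5-bis(benzyloxy)-4-methoxybenzaldehyde | COc1c(OCc2ccccc2)cc(C=O)cc1OCc1ccccc1 | intermediate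
17 | methyl methoxyacetate | COCC(=O)OC | starting material
18 | methyl (Z)-3-[3,5-bis(benzyloxy)-4-methoxyphenyl]-2-methoxyprop-2-enoate | CO/C(C(=O)OC)=C\c1cc(OCc2ccccc2)c(OC)c(OCc2ccccc2)c1 | intermediate (not isolated)
19 | (Z)-3-[3,5-bis(benzyloxy)-4-methoxyphenyl]-2-methoxyprop-2-enoic acid | CO/C(C(=O)O)=C\c1cc(OCc2ccccc2)c(OC)c(OCc2ccccc2)c1 | intermediate
20 | 4-(benzyloxy)-6-fluoro-3,5-dimethoxy-1,2-didehydrobenzene (ring A aryne) | COC1=C(OCc2ccccc2)C(OC)=C(F)C#C1 | intermediate (not isolated)
21 | (Z)-1-[4-(benzyloxy)-6-fluoro-2-hydroxy-3,5-dimethoxyphenyl]-3-[3,5-bis(benzyloxy)-4-methoxyphenyl]-2-methoxyprop-2-en-1-one | CO/C(C(=O)c1c(O)c(OC)c(OCc2ccccc2)c(OC)c1F)=C\c1cc(OCc2ccccc2)c(OC)c(OCc2ccccc2)c1 | intermediate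
22 | 7-(benzyloxy)-2-[3,5-bis(benzyloxy)-4-methoxyphenyl]-5-fluoro-3,6,8-trimethoxy-2,3-dihydro-4H-chromen-4-one (mixture of stereoisomers) | COC1C(=O)c2c(F)c(OC)c(OCc3ccccc3)c(OC)c2OC1c1cc(OCc2ccccc2)c(OC)c(OCc2ccccc2)c1 | intermediate (not isolated)
23 | 7-(benzyloxy)-2-[3,5-bis(benzyloxy)-4-methoxyphenyl]-5-fluoro-3,6,8-trimethoxy-4H-chromen-4-one | COc1c(-c2cc(OCc3ccccc3)c(OC)c(OCc3ccccc3)c2)oc2c(OC)c(OCc3ccccc3)c(OC)c(F)c2c1=O | intermediate
24 | 5,7-bis(benzyloxy)-2-[3,5-bis(benzyloxy)-4-methoxyphenyl]-3,6,8-trimethoxy-4H-chromen-4-one | COc1c(-c2cc(OCc3ccccc3)c(OC)c(OCc3ccccc3)c2)oc2c(OC)c(OCc3ccccc3)c(OC)c(OCc3ccccc3)c2c1=O | intermediate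
25 | 5,7,3',5'-tetrahydroxy-3,6,8,4'-tetramethoxyflavone | COc1c(O)cc(-c2oc3c(OC)c(O)c(OC)c(O)c3c(=O)c2OC)cc1O | target

## Step count and risks

Total step count: 14. Longest linear sequence: 10 steps (steps 1 to 6, then 11 to 14). The ring B branch (steps 7 to 10) joins at step 11.

**Step 11 (key step).** The most likely failure is insufficient discrimination between the two aryne carbons. Both are flanked by a σ-acceptor and the methoxy side is the more crowded, so a sizeable share of the carboxylate may add at C4a and lead to the isomeric ketone. Further losses may come from protonation of the aryl anion before the acyl shift, from loss of fluoride from the ortho-fluoroaryl anion, and from capture of the aryne by the enol-ether double bond. The fallback sets out from bromophenol 8 and acid 19. Carbodiimide esterification should give 3-(benzyloxy)-6-bromo-5-fluoro-2,4-dimethoxyphenyl (Z)-3-[3,5-bis(benzyloxy)-4-methoxyphenyl]-2-methoxyprop-2-enoate F1. Treatment with n-BuLi in THF at −100 °C exchanges bromine for lithium at C4a, and the same aryl anion as in the aryne route, now formed at a fixed position, should transfer the acyl group from oxygen to carbon (exchange-induced anionic Fries shift). The route is rejoined at 21.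

**Step 2.** Selectfluor is also a one-electron oxidant, so over-fluorination, oxidative dealkylation of the electron-rich ring and incomplete conversion (arene and fluoroarene are hard to separate) are the likely problems. The fallback sets out from 2: bromination with NBS should give 2-(benzyloxy)-4-bromo-1,3-dimethoxybenzene F2, and bromine–lithium exchange with n-BuLi at −78 °C followed by N-fluorobenzenesulfonimide fluorinates at the position fixed by the bromine. The route is rejoined at 3.

**Step 13.** Ring A carries alkoxy donors ortho and para to C5, so the addition step may be slow, and the hard alkoxide may instead attack C2 and open the pyranone ring. The fallback sets out from 23 and uses acetohydroxamic acid with K2CO3 in DMSO at 80 °C. The weakly basic α-effect oxygen nucleophile should displace fluoride to give N-({7-(benzyloxy)-2-[3,5-bis(benzyloxy)-4-methoxyphenyl]-3,6,8-trimethoxy-4-oxo-4H-chromen-5-yl}oxy)acetamide F3, which fragments in the same flask by a Lossen-type rearrangement to 7-(benzyloxy)-2-[3,5-bis(benzyloxy)-4-methoxyphenyl]-5-hydroxy-3,6,8-trimethoxy-4H-chromen-4-one F4. Hydrogenolysis of F4 under the conditions of step 14 rejoins the route at 25.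

**Step 6.** The ortho-fluoroaryllithium may lose LiF before the silyl shift, or butyllithium may deprotonate a benzylic position and set off a Wittig rearrangement. The fallback sets out from phenol 7:
- Isopropyl isocyanate should give 3-(benzyloxy)-5-fluoro-2,4-dimethoxyphenyl N-(propan-2-yl)carbamate F5.
- N-silylation (TMSOTf, TMEDA), then n-BuLi at −78 °C, deprotonates the position between the carbamate oxygen and fluorine, and TMSCl gives 3-(benzyloxy)-5-fluoro-2,4-dimethoxy-6-(trimethylsilyl)phenyl N-(propan-2-yl)carbamate F6.
- Diethylamine with DBU releases 3-(benzyloxy)-5-fluoro-2,4-dimethoxy-6-(trimethylsilyl)phenol F7, which is triflated in the same flask with N-phenyltriflimide.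

The route is rejoined at 12.

**Step 12.** HI at 120 °C may remove benzyl groups, ring B may be iodinated, or the reaction may stop at the flavanone. The fallback sets out from 21: NaOAc in refluxing ethanol closes ring C to flavanone 22, which is isolated, and DDQ in refluxing dioxane dehydrogenates it by hydride abstraction from C2. The route is rejoined at 23. No compound outside the list is made (none F0).

## Further compounds

F1 | step 11 | 3-(benzyloxy)-6-bromo-5-fluoro-2,4-dimethoxyphenyl (Z)-3-[3,5-bis(benzyloxy)-4-methoxyphenyl]-2-methoxyprop-2-enoate | CO/C(C(=O)Oc1c(OC)c(OCc2ccccc2)c(OC)c(F)c1Br)=C\c1cc(OCc2ccccc2)c(OC)c(OCc2ccccc2)c1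
F2 | step 2 | 2-(benzyloxy)-4-bromo-1,3-dimethoxybenzene | COc1ccc(Br)c(OC)c1OCc1ccccc1
F3 | step 13 | N-({7-(benzyloxy)-2-[3,5-bis(benzyloxy)-4-methoxyphenyl]-3,6,8-trimethoxy-4-oxo-4H-chromen-5-yl}oxy)acetamide | CC(=O)NOc1c(OC)c(OCc2ccccc2)c(OC)c2oc(-c3cc(OCc4ccccc4)c(OC)c(OCc4ccccc4)c3)c(OC)c(=O)c12
F4 | step 13 | 7-(benzyloxy)-2-[3,5-bis(benzyloxy)-4-methoxyphenyl]-5-hydroxy-3,6,8-trimethoxy-4H-chromen-4-one | COc1c(-c2cc(OCc3ccccc3)c(OC)c(OCc3ccccc3)c2)oc2c(OC)c(OCc3ccccc3)c(OC)c(O)c2c1=O
F5 | step 6 | 3-(benzyloxy)-5-fluoro-2,4-dimethoxyphenyl N-(propan-2-yl)carbamate | CC(C)NC(=O)Oc1cc(F)c(OC)c(OCc2ccccc2)c1OC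
F6 | step 6 | 3-(benzyloxy)-5-fluoro-2,4-dimethoxy-6-(trimethylsilyl)phenyl N-(propan-2-yl)carbamate | CC(C)NC(=O)Oc1c([Si](C)(C)C)c(F)c(OC)c(OCc2ccccc2)c1OC
F7 | step 6 | 3-(benzyloxy)-5-fluoro-2,4-dimethoxy-6-(trimethylsilyl)phenol | COc1c(O)c([Si](C)(C)C)c(F)c(OC)c1OCc1ccccc1
F0 | step 12 | none | none
A1 | alternative 1 | 5,7-bis(benzyloxy)-2-(3,5-diacetoxy-4-methoxyphenyl)-3,6,8-trimethoxy-4H-chromen-4-one | COc1c(OC(C)=O)cc(-c2oc3c(OC)c(OCc4ccccc4)c(OC)c(OCc4ccccc4)c3c(=O)c2OC)cc1OC(C)=O
A2 | alternative 1 | 1-[2,4-bis(benzyloxy)-3,5-dimethoxyphenyl]-3-(3,5-diacetoxy-4-methoxyphenyl)-2-methoxypropane-1,3-dione (racemic, labile centre) | COC(C(=O)c1cc(OC)c(OCc2ccccc2)c(OC)c1OCc1ccccc1)C(=O)c1cc(OC(C)=O)c(OC)c(OC(C)=O)c1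
A3 | alternative 2 | 1-[4-(benzyloxy)-2,6-dihydroxy-3,5-dimethoxyphenyl]-3-[3,5-bis(benzyloxy)-4-methoxyphenyl]-2-methoxypropane-1,3-dione (racemic, labile centre) | COC(C(=O)c1c(O)c(OC)c(OCc2ccccc2)c(OC)c1O)C(=O)c1cc(OCc2ccccc2)c(OC)c(OCc2ccccc2)c1
A4 | alternative 2 | 4-(benzyloxy)-6-{4-[3,5-bis(benzyloxy)-4-methoxyphenyl]-3-methoxy-2,4-dioxobutyl}-3,5-dimethoxy-2H-pyran-2-one (racemic, labile centre) | COC(C(=O)Cc1oc(=O)c(OC)c(OCc2ccccc2)c1OC)C(=O)c1cc(OCc2ccccc2)c(OC)c(OCc2ccccc2)c1
A5 | alternative 3 | 2-[3,5-bis(benzyloxy)-4-methoxyphenyl]-7-tert-butoxy-5,8-dihydroxy-3,6-dimethoxy-4H-chromen-4-one | COc1c(OCc2ccccc2)cc(-c2oc3c(O)c(OC(C)(C)C)c(OC)c(O)c3c(=O)c2OC)cc1OCc1ccccc1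
A6 | alternative 3 | 4-{6-[3,5-bis(benzyloxy)-4-methoxyphenyl]-5-methoxy-4-oxo-4H-pyran-3-yl}-2-tert-butoxy-4-hydroxy-3-methoxycyclobut-2-en-1-one (racemic) | COC1=C(OC(C)(C)C)C(=O)C1(O)c1coc(-c2cc(OCc3ccccc3)c(OC)c(OCc3ccccc3)c2)c(OC)c1=O
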